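The route rests on disconnecting the C8a–C1 bond of ring A. It exploits the C5,C6 catechol of ring B. Two-electron oxidation gives an o-quinone in which C8a is the β-carbon of the C5 enone, so a ring carbon that is normally nucleophilic accepts the prenyl-type alkene tethered through C4. One operation closes ring A, sets C1 relative to C4, leaves an isopropenyl group and returns the catechol. The precursor is 3-[(S)-6-methylhept-5-en-2-yl]catechol carrying a spectator chlorine at the future C8. The chlorine steers both benzylic groups pseudo-axial (trans), blocks the second β-carbon and later becomes the handle for the pyrone.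

Key step: step 7

Remark a: locants C1–C8a are those of the tetralin core of the target (C1 isopropyl, C4 methyl, C5 and C6 OH, C7 CHO, C8 pyronyl) and are used for all precursors, open-chain ones included; primed locants belong to the pyrone.
Remark b (assumption): the sense of induction in step 4 is matched by choosing the ligand enantiomer (both are available) that delivers the S-configured butene 6.
Remark c (assumption): the C8–C3' axis is not defined in the target structure and is treated as carrying no fixed configuration.

Step 1
Reactants: 1 5-chloro-2-hydroxy-3-methoxybenzaldehyde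
Product: 2 5-chloro-2,3-dihydroxybenzaldehyde
Conditions: BBr3, CH2Cl2, −78 °C to rt; H2O
Reagents that add atoms: none
Why: Boron tribromide cleavage of an aryl methyl ether (Lewis-acid dealkylation) is routine for o-vanillin-type aldehydes, leaves the formyl and chloro groups alone at this temperature, and starts from a compound in which the halogen already sits para to the future C5 oxygen, that is at C8.

Step 2
Reactants: 2 5-chloro-2,3-dihydroxybenzaldehyde
Product: 3 5-chloro-2,3-bis(methoxymethoxy)benzaldehyde
Conditions: NaH, MOMCl, DMF, 0 °C to rt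
Reagents that add atoms: chloromethyl methyl ether (MOMCl), COCCl
Why: Williamson-type O-alkylation of the bis-phenoxide gives the bis-acetal ether, which is inert to the ylide, nickel hydride, borane and aqueous base of the next steps.

Step 3
Reactants: 3 5-chloro-2,3-bis(methoxymethoxy)benzaldehyde
Product: 4 5-chloro-1-ethenyl-2,3-bis(methoxymethoxy)benzene
Conditions: Ph3PCH3Br, KOt-Bu, THF, 0 °C to rt
Reagents that add atoms: methyltriphenylphosphonium bromide, C[P+](c1ccccc1)(c1ccccc1)c1ccccc1.[Br-]
Why: Wittig methylenation of a non-enolisable benzaldehyde is reliable, and the new CH2 carbon becomes the C4 methyl group.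

Step 4
Reactants: 4 5-chloro-1-ethenyl-2,3-bis(methoxymethoxy)benzene, 5 ethylene
Product: 6 1-[(2S)-but-3-en-2-yl]-5-chloro-2,3-bis(methoxymethoxy)benzene
Conditions: [Ni(C3H5)Br]2 (1 mol %), BINOL-derived N,N-bis(1-phenylethyl)phosphoramidite (2 mol %, enantiomer per remark b), NaB[3,5-(CF3)2C6H3]4, ethylene (1 atm), CH2Cl2, −70 °C
Reagents that add atoms: none
Why: In this asymmetric hydrovinylation a cationic nickel hydride adds to the styrene in the Markovnikov sense, ethylene inserts and β-hydride elimination releases the 3-arylbut-1-ene, the chiral phosphoramidite fixing the S configuration of the future C4, and ortho-alkoxy and halogenated styrenes belong to the known scope.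

Step 5
Reactants: 6 1-[(2S)-but-3-en-2-yl]-5-chloro-2,3-bis(methoxymethoxy)benzene, 7 1-bromo-2-methylprop-1-ene
Product: 9 5-chloro-1-[(2S)-6-methylhept-5-en-2-yl]-2,3-bis(methoxymethoxy)benzene, via alkylborane 8 (not isolated)
Conditions: 9-BBN, THF, 0 °C to rt; then 7, Pd(dppf)Cl2 (3 mol %), aq. NaOH (3 M), THF, 60 °C
Reagents that add atoms: 9-borabicyclo[3.3.1]nonane, B1C2CCCC1CCC2 (its boron bicycle stays in 8 only)
Why: Anti-Markovnikov hydroboration followed by B-alkyl Suzuki–Miyaura coupling joins C2 to the alkenyl carbon C1, the alkenyl bromide undergoing oxidative addition with dppf-ligated palladium whereas the aryl chloride does not, and the stereocentre is not touched.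

Step 6
Reactants: 9 5-chloro-1-[(2S)-6-methylhept-5-en-2-yl]-2,3-bis(methoxymethoxy)benzene
Product: 10 5-chloro-3-[(2S)-6-methylhept-5-en-2-yl]benzene-1,2-diol
Conditions: HCl (0.5 M in MeOH), 40 °C, argon
Reagents that add atoms: none
Why: Acid-catalysed acetal exchange with methanol frees both phenols under conditions routinely survived by prenyl groups, and any tertiary cation formed from the alkene could only close onto oxygen or carbon through an eight- or seven-membered ring.

Step 7
Reactants: 10 5-chloro-3-[(2S)-6-methylhept-5-en-2-yl]benzene-1,2-diol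
Product: 12 (1R,4S)-8-chloro-4-methyl-1-(prop-1-en-2-yl)-1,2,3,4-tetrahydronaphthalene-5,6-diol (trans), via o-quinone 11 (not isolated)
Conditions: Ag2O, MgSO4, CH2Cl2, 0 °C, dark; filter under argon; dilute to 2 mM; 2,6-di-tert-butyl-4-methylpyridine, BF3·OEt2, −78 to −40 °C; aq. NaHCO3
Reagents that add atoms: none
Why: Proposed new method: Ag2O dehydrogenates the catechol to o-quinone 11, in which C8a is the β-carbon of the C5 enone, and once the silver residues are filtered off BF3 on the carbonyl oxygens lets alkene carbon C1 bond to C8a while the side-chain methyl group lying over C4a gives up a hydrogen (concerted ene, or a short-lived tertiary cation losing the same proton), after which enolisation restores the aromatic catechol. The closest known chemistry is the BF3-induced cyclisation of bisabolane quinones bearing this very side chain (perezone to the pipitzols), Lewis-acid conjugate addition of alkenes and allylsilanes to quinones, and the carbonyl-ene closure of citronellal to isopulegol. Ring A forms by a six-membered closure that is exo for the alkene and endo for the C4a=C8a bond, and the three-carbon tether cannot bring C1 to C8 or C7. The new C1 centre is controlled by C4 through allylic 1,3-strain on both peri flanks: C4–H eclipses the C5 carbonyl, so the chain folds over one face and the C4 methyl points to the other, while the C8 chlorine forbids an outward isopropylidene, which must lie over the ring on the chain side, so both groups end pseudo-axial, that is trans (1R,4S). The step also needs attack at C8a and not at the C5 carbonyl carbon or the ipso carbon C4a; only the C8a adduct can aromatise and is thus drained irreversibly, whereas the other adducts stay non-aromatic and can revert under the Lewis acid. Removal of the oxidant before the acid, high dilution and a hindered pyridine are there to hold back hydrogen exchange between product catechol and unreacted quinone and acid-induced migration of the new double bond.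

Step 8
Reactants: 12 (1R,4S)-8-chloro-4-methyl-1-(prop-1-en-2-yl)-1,2,3,4-tetrahydronaphthalene-5,6-diol
Product: 13 (1R,4S)-8-chloro-4-methyl-5,6-bis(methoxymethoxy)-1-(prop-1-en-2-yl)tetralin
Conditions: NaH, MOMCl, DMF, 0 °C, argon
Reagents that add atoms: chloromethyl methyl ether (MOMCl), COCCl
Why: Williamson-type O-alkylation masks the oxidation-prone catechol at once and installs at O6 the directing group needed in step 10.

Step 9
Reactants: 13 (1R,4S)-8-chloro-4-methyl-5,6-bis(methoxymethoxy)-1-(prop-1-en-2-yl)tetralin
Product: 14 (1R,4S)-8-chloro-1-isopropyl-4-methyl-5,6-bis(methoxymethoxy)tetralin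
Conditions: H2 (1 atm), RhCl(PPh3)3 (5 mol %), benzene–EtOH, rt
Reagents that add atoms: none
Why: Homogeneous hydrogenation with RhCl(PPh3)3 is the standard way to saturate an isopropenyl group selectively, spares the aryl chloride and the acetals, creates no stereocentre and does not touch C1.

Step 10
Reactants: 14 (1R,4S)-8-chloro-1-isopropyl-4-methyl-5,6-bis(methoxymethoxy)tetralin
Product: 16 (1R,4S)-8-chloro-1-isopropyl-4-methyl-5,6-bis(methoxymethoxy)tetralin-7-carbaldehyde, via aryllithium 15 (not isolated)
Conditions: s-BuLi, TMEDA, THF, −78 °C; DMF, −78 °C to 0 °C; H2O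
Reagents that add atoms: N,N-dimethylformamide, CN(C)C=O; sec-butyllithium, CCC(C)[Li] (lithium stays in 15 only)
Why: Directed ortho-metalation and formylation must occur at C7, the only ring C–H, which is acidified by the flanking acetal oxygen and chlorine, and −78 °C keeps the ortho-chloroaryllithium from losing LiCl to an aryne.

Step 11
Reactants: 17 4-hydroxy-6-methyl-2H-pyran-2-one
Product: 18 4-(methoxymethoxy)-6-methyl-2H-pyran-2-one
Conditions: MOMCl, i-Pr2NEt, CH2Cl2, 0 °C to rt
Reagents that add atoms: chloromethyl methyl ether (MOMCl), COCCl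
Why: O-alkylation of the vinylogous acid with a hard electrophile gives the 4-O-acetal of the 2-pyrone tautomer, the behaviour that makes acetal-protected tetronates and 4-alkoxy-2-pyrones standard intermediates.

Step 12
Reactants: 19 4-hydroxybenzaldehyde
Product: 20 4-(methoxymethoxy)benzaldehyde
Conditions: MOMCl, i-Pr2NEt, CH2Cl2, 0 °C to rt
Reagents that add atoms: chloromethyl methyl ether (MOMCl), COCCl
Why: Williamson-type O-alkylation protects the phenol with the same acid-labile group as all other hydroxyls, so that one final operation suffices.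

Step 13
Reactants: 18 4-(methoxymethoxy)-6-methyl-2H-pyran-2-one, 20 4-(methoxymethoxy)benzaldehyde
Product: 24 4-(methoxymethoxy)-6-{(E)-2-[4-(methoxymethoxy)phenyl]ethenyl}-2H-pyran-2-one, via lithium dienolate 21 (not isolated), via lithium aldolate 22 (not isolated), via mesylate 23 (not isolated)
Conditions: LiHMDS, THF, −78 °C; 20; MsCl, −78 to 0 °C; DBU, rt
Reagents that add atoms: lithium hexamethyldisilazide, [Li]N([Si](C)(C)C)[Si](C)(C)C (lithium stays in 21 and 22 only); methanesulfonyl chloride, CS(=O)(=O)Cl (mesyl group stays in 23 only)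
Why: This is a vinylogous aldol addition followed by mesylation and E1cB elimination, in which the silylamide removes only a proton of the C6' methyl group (the vinylic C3'–H is beyond its reach) and the elimination gives the fully conjugated, thermodynamically preferred E-alkene.

Step 14
Reactants: 24 4-(methoxymethoxy)-6-{(E)-2-[4-(methoxymethoxy)phenyl]ethenyl}-2H-pyran-2-one, 16 (1R,4S)-8-chloro-1-isopropyl-4-methyl-5,6-bis(methoxymethoxy)tetralin-7-carbaldehyde
Product: 27 (1R,4S)-1-isopropyl-4-methyl-5,6-bis(methoxymethoxy)-8-{4-(methoxymethoxy)-6-[(E)-2-(4-(methoxymethoxy)phenyl)ethenyl]-2-oxo-2H-pyran-3-yl}tetralin-7-carbaldehyde, via 3-lithiopyrone 25 (not isolated), via pyronylzinc chloride 26 (not isolated)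
Conditions: LDA, THF, −78 °C; ZnCl2, −78 °C to rt; 16, Pd2(dba)3 (2.5 mol %), RuPhos (10 mol %), THF–NMP, 70 °C
Reagents that add atoms: lithium diisopropylamide, [Li]N(C(C)C)C(C)C (lithium stays in 25 only); zinc chloride, Cl[Zn]Cl (zinc and chlorine stay in 26 only)
Why: Directed metalation at C3' (between the lactone carbonyl and the acetal oxygen, no acidic methyl being left), transmetalation to zinc and Negishi coupling form the C8–C3' bond, since the zinc reagent tolerates the formyl group, that group activates the neighbouring C–Cl bond towards zerovalent palladium, and the bulky dialkylbiarylphosphine is made for biaryls with four ortho substituents.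

Step 15
Reactants: 27 (1R,4S)-1-isopropyl-4-methyl-5,6-bis(methoxymethoxy)-8-{4-(methoxymethoxy)-6-[(E)-2-(4-(methoxymethoxy)phenyl)ethenyl]-2-oxo-2H-pyran-3-yl}tetralin-7-carbaldehyde
Product: 28 heimiomycin A
Conditions: HCl (1.25 M in MeOH), THF, 40 °C, argon; H2O
Reagents that add atoms: none
Why: Acid-catalysed acetal exchange removes all four methoxymethyl groups, methanol traps the formaldehyde unit, any transient acetal of the hydrogen-bonded aldehyde falls apart on adding water, and neither stereocentre nor the E-alkene is affected.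

Compound list
1 | 5-chloro-2-hydroxy-3-methoxybenzaldehyde | COc1cc(Cl)cc(C=O)c1O | starting material
2 | 5-chloro-2,3-dihydroxybenzaldehyde | O=Cc1cc(Cl)cc(O)c1O | intermediate
3 | 5-chloro-2,3-bis(methoxymethoxy)benzaldehyde | COCOc1cc(Cl)cc(C=O)c1OCOC | intermediate
4 | 5-chloro-1-ethenyl-2,3-bis(methoxymethoxy)benzene | C=Cc1cc(Cl)cc(OCOC)c1OCOC | intermediate
5 | ethylene | C=C | starting material
6 | 1-[(2S)-but-3-en-2-yl]-5-chloro-2,3-bis(methoxymethoxy)benzene | C=C[C@H](C)c1cc(Cl)cc(OCOC)c1OCOC | intermediate
7 | 1-bromo-2-methylprop-1-ene | CC(C)=CBr | starting material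
8 | 9-{(3S)-3-[5-chloro-2,3-bis(methoxymethoxy)phenyl]butyl}-9-borabicyclo[3.3.1]nonane | B1(C2CCCC1CCC2)CC[C@H](C)c1cc(Cl)cc(OCOC)c1OCOC | intermediate
9 | 5-chloro-1-[(2S)-6-methylhept-5-en-2-yl]-2,3-bis(methoxymethoxy)benzene | CC(C)=CCC[C@H](C)c1cc(Cl)cc(OCOC)c1OCOC | intermediate
10 | 5-chloro-3-[(2S)-6-methylhept-5-en-2-yl]benzene-1,2-diol | CC(C)=CCC[C@H](C)c1cc(Cl)cc(O)c1O | intermediate
11 | 5-chloro-3-[(2S)-6-methylhept-5-en-2-yl]cyclohexa-3,5-diene-1,2-dione | CC(C)=CCC[C@H](C)C1=CC(Cl)=CC(=O)C1=O | intermediate
12 | (1R,4S)-8-chloro-4-methyl-1-(prop-1-en-2-yl)-1,2,3,4-tetrahydronaphthalene-5,6-diol | CC(=C)[C@H]1CC[C@H](C)c2c(O)c(O)cc(Cl)c21 | intermediate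
13 | (1R,4S)-8-chloro-4-methyl-5,6-bis(methoxymethoxy)-1-(prop-1-en-2-yl)tetralin | CC(=C)[C@H]1CC[C@H](C)c2c(OCOC)c(OCOC)cc(Cl)c21 | intermediate
14 | (1R,4S)-8-chloro-1-isopropyl-4-methyl-5,6-bis(methoxymethoxy)tetralin | CC(C)[C@H]1CC[C@H](C)c2c(OCOC)c(OCOC)cc(Cl)c21 | intermediate
15 | (1R,4S)-8-chloro-1-isopropyl-7-lithio-4-methyl-5,6-bis(methoxymethoxy)tetralin | CC(C)[C@H]1CC[C@H](C)c2c(OCOC)c(OCOC)c([Li])c(Cl)c21 | intermediate
16 | (1R,4S)-8-chloro-1-isopropyl-4-methyl-5,6-bis(methoxymethoxy)tetralin-7-carbaldehyde | CC(C)[C@H]1CC[C@H](C)c2c(OCOC)c(OCOC)c(C=O)c(Cl)c21 | intermediate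
17 | 4-hydroxy-6-methyl-2H-pyran-2-one | Cc1cc(O)cc(=O)o1 | starting material
18 | 4-(methoxymethoxy)-6-methyl-2H-pyran-2-one | Cc1cc(OCOC)cc(=O)o1 | intermediate
19 | 4-hydroxybenzaldehyde | O=Cc1ccc(O)cc1 | starting material
20 | 4-(methoxymethoxy)benzaldehyde | COCOc1ccc(C=O)cc1 | intermediate
21 | lithium dienolate of 18 (2-lithiooxy-4-(methoxymethoxy)-6-methylidene-6H-pyran) | C=C1C=C(OCOC)C=C(O[Li])O1 | intermediate
22 | lithium 2-[4-(methoxymethoxy)-2-oxo-2H-pyran-6-yl]-1-[4-(methoxymethoxy)phenyl]ethanolate (racemic) | [Li]OC(Cc1cc(OCOC)cc(=O)o1)c1ccc(OCOC)cc1 | intermediate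
23 | 2-[4-(methoxymethoxy)-2-oxo-2H-pyran-6-yl]-1-[4-(methoxymethoxy)phenyl]ethyl methanesulfonate (racemic) | CS(=O)(=O)OC(Cc1cc(OCOC)cc(=O)o1)c1ccc(OCOC)cc1 | intermediate
24 | 4-(methoxymethoxy)-6-{(E)-2-[4-(methoxymethoxy)phenyl]ethenyl}-2H-pyran-2-one | COCOc1ccc(/C=C/c2cc(OCOC)cc(=O)o2)cc1 | intermediate
25 | 3-lithio derivative of 24 | COCOc1ccc(/C=C/c2cc(OCOC)c([Li])c(=O)o2)cc1 | intermediate
26 | 3-(chlorozincio) derivative of 24 | COCOc1ccc(/C=C/c2cc(OCOC)c([Zn]Cl)c(=O)o2)cc1 | intermediate
27 | tetrakis(methoxymethyl) ether of heimiomycin A, (1R,4S) | CC(C)[C@H]1CC[C@H](C)c2c(OCOC)c(OCOC)c(C=O)c(-c3c(OCOC)cc(/C=C/c4ccc(OCOC)cc4)oc3=O)c21 | intermediate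
28 | heimiomycin A, (1R,4S) | CC(C)[C@H]1CC[C@H](C)c2c(O)c(O)c(C=O)c(-c3c(O)cc(/C=C/c4ccc(O)cc4)oc3=O)c21 | target

Total step count: 15. Longest linear sequence: 12 (steps 1–10, 14, 15).

Steps most likely to fail

1. Step 7. Several processes may interfere:
- hydrogen exchange between the catechol being formed and quinone still present;
- Diels–Alder self-dimerisation of the quinone, or its tautomerisation to a quinone methide, which would erode C4;
- bonding of the alkene to the C5 carbonyl carbon or to the ipso carbon;
- leakage through an open cation with loss of the 1,4-induction.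

The fallback uses known chemistry, sets out from 9 and comes back at 13, so that 10–12 are by-passed. The side chain is oxidised instead of the ring. Riley allylic oxidation of the E-methyl group of 9 (SeO2 cat., t-BuOOH, CH2Cl2) should give (2E,6S)-6-[5-chloro-2,3-bis(methoxymethoxy)phenyl]-2-methylhept-2-en-1-ol F1. An intramolecular Friedel–Crafts allylic alkylation follows, of the kind used to make 1-vinyltetralins from arene-tethered allylic alcohols (AgOTf or Ph3PAuCl/AgOTf, ClCH2CH2Cl). In it C8a, which is para to the C6 oxygen, attacks C1 with allylic transposition and loss of water. This should give 13 directly, with the same two peri flanks directing C1.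

2. Step 14. Oxidative addition and reductive elimination at the doubly flanked C8 may be slow. The zinc reagent may add to the formyl group, and the metalated pyrone may be protonated before it couples. The fallback sets out from 16 and 24 and comes back at 27, with the roles of the partners exchanged. Miyaura borylation of 16 (B2pin2, Pd2(dba)3, XPhos, KOAc, dioxane, 100 °C) brings only a small boryl group to C8. It should give (1R,4S)-1-isopropyl-4-methyl-5,6-bis(methoxymethoxy)-8-(4,4,5,5-tetramethyl-1,3,2-dioxaborolan-2-yl)tetralin-7-carbaldehyde F2. Electrophilic bromination of 24 at its most nucleophilic carbon C3' (NBS, MeCN, 0 °C) should give 3-bromo-4-(methoxymethoxy)-6-{(E)-2-[4-(methoxymethoxy)phenyl]ethenyl}-2H-pyran-2-one F3. Suzuki–Miyaura coupling of the two (Pd(OAc)2, SPhos, K3PO4, toluene–H2O, 80 °C) places the easy oxidative addition on the pyrone and leads to 27.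

3. Step 4. The ortho acetal oxygens may chelate and inhibit the cationic nickel catalyst. The product alkene may isomerise into conjugation, and the induction may be insufficient for an ortho-substituted styrene. The fallback sets out from 4 and comes back at 6. Copper-hydride-catalysed enantioselective Markovnikov hydroboration (CuCl, NaOt-Bu, DTBM-Segphos, pinacolborane, toluene) should give 2-{(1R)-1-[5-chloro-2,3-bis(methoxymethoxy)phenyl]ethyl}-4,4,5,5-tetramethyl-1,3,2-dioxaborolane F4. Zweifel olefination (vinylmagnesium bromide; I2; NaOMe, THF, −78 °C to rt) then exchanges boron for vinyl with retention of configuration to give 6.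

Further compounds
F1 | step 7 | (2E,6S)-6-[5-chloro-2,3-bis(methoxymethoxy)phenyl]-2-methylhept-2-en-1-ol | OC/C(C)=C/CC[C@H](C)c1cc(Cl)cc(OCOC)c1OCOC
F2 | step 14 | (1R,4S)-1-isopropyl-4-methyl-5,6-bis(methoxymethoxy)-8-(4,4,5,5-tetramethyl-1,3,2-dioxaborolan-2-yl)tetralin-7-carbaldehyde | CC(C)[C@H]1CC[C@H](C)c2c(OCOC)c(OCOC)c(C=O)c(B3OC(C)(C)C(C)(C)O3)c21
F3 | step 14 | 3-bromo-4-(methoxymethoxy)-6-{(E)-2-[4-(methoxymethoxy)phenyl]ethenyl}-2H-pyran-2-one | COCOc1ccc(/C=C/c2cc(OCOC)c(Br)c(=O)o2)cc1
F4 | step 4 | 2-{(1R)-1-[5-chloro-2,3-bis(methoxymethoxy)phenyl]ethyl}-4,4,5,5-tetramethyl-1,3,2-dioxaborolane | CC1(C)OB(OC1(C)C)[C@H](C)c1cc(Cl)cc(OCOC)c1OCOC
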